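The route rests on opening the pyran ring of the chromene (O1, C2, C3, C4, C4a, C8a) at O1–C2 and C3=C4, which leads back to a salicylaldehyde and an isobutenyl unit. The key step, a catalytic Petasis borono-Mannich/amine-elimination/oxa-6π-electrocyclisation cascade, exploits the phenolic oxygen (future O1) ortho to the formyl carbon (future C4): it delivers the 2-methylpropenyl group from boron to C4, then closes onto the gem-dimethyl carbon C2. The precursor is 5-bromo-2-hydroxy-4-methoxybenzaldehyde; its bromine (at future C6) becomes a boronic acid, and a nickel-catalysed enantioselective hydroarylation of a benzofuranyl 1,3-diene finally joins the halves and sets the (S)-stereocentre.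

Key step: step 1

Remark on the chemistry: the sense of induction of the nickel catalyst in step 7 cannot be read from the ligand alone. Both ligand antipodes are available; the one that gives the (S)-product is fixed in a pilot run and the configuration confirmed by chiroptical comparison. Compounds 1, 2, 9 and 11 are taken as catalogue materials.

Step 1
Reactants: 1 5-bromo-2-hydroxy-4-methoxybenzaldehyde; 2 (2-methylprop-1-en-1-yl)boronic acid
Product: 5 6-bromo-7-methoxy-2,2-dimethyl-2H-chromene, via allylic aminophenol 3 (not isolated), via ortho-quinone methide 4 (not isolated)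
Conditions: Bn2NH (40 mol %), 2 (1.5 equiv), 1,4-dioxane, 90 °C
Reagents that add atoms: none
Why: Dibenzylamine condenses with the formyl group of 1 to an iminium phenoxide, the ortho phenolic oxygen binds the boronic acid as a tetracoordinate boronate, and the 2-methylprop-1-enyl group migrates intramolecularly to the iminium carbon (Petasis borono-Mannich reaction), which creates the C4–C3 bond in aminophenol 3. At 90 °C this ortho-hydroxybenzylic allylic amine expels dibenzylamine, which re-enters the cycle, and gives ortho-quinone methide 4. Thermal disrotatory oxa-6π electrocyclisation of this 1-oxatriene closes the six-membered pyran ring by O1–C2 bond formation at the gem-dimethyl terminus, turns C4–C3 into the C3=C4 double bond and restores aromaticity. The closest known reaction type is the amine-catalysed Petasis condensation of salicylaldehydes with alkenylboronic acids to 2H-chromenes. No stereocentre is formed. The step needs chemoselectivity, secured because no transition metal is present to touch the aryl bromide, and site selectivity, secured because only the hydroxyl ortho to the aldehyde can bind boron and reach C2.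

Step 2
Reactants: 5 6-bromo-7-methoxy-2,2-dimethyl-2H-chromene
Product: 8 (7-methoxy-2,2-dimethyl-2H-chromen-6-yl)boronic acid, via aryllithium 6 (not isolated), via lithium triisopropoxyborate 7 (not isolated)
Conditions: n-BuLi, THF, −78 °C; B(OiPr)3, −78 °C → rt; 1 M HCl to pH 5–6, 0 °C
Reagents that add atoms: triisopropyl borate, CC(C)OB(OC(C)C)OC(C)C; water, O
Why: Bromine–lithium exchange at −78 °C is faster than any attack on the chromene, the aryllithium is trapped by the borate as an ate complex, and mild hydrolysis releases the boronic acid (halogen–metal exchange/borylation).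

Step 3
Reactants: 9 1-(2,4-dihydroxyphenyl)ethan-1-one
Product: 10 1-(2,4-dihydroxy-5-iodophenyl)ethan-1-one
Conditions: ICl (1.05 equiv), AcOH, rt
Reagents that add atoms: iodine monochloride, ClI
Why: Electrophilic aromatic iodination under acidic, non-chelating conditions should occur at C5, para to the 2-hydroxyl and ortho to the 4-hydroxyl, because C3 between the two hydroxyls is the more hindered site.

Step 4
Reactants: 10 1-(2,4-dihydroxy-5-iodophenyl)ethan-1-one; 11 (2E)-3-methylpent-2-en-4-yn-1-ol
Product: 13 1-[6-hydroxy-2-[(2E)-4-hydroxybut-2-en-2-yl]-1-benzofuran-5-yl]ethan-1-one, via ortho-alkynylphenol 12 (not isolated)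
Conditions: PdCl2(PPh3)2 (3 mol %), CuI (6 mol %), Et3N, DMF, 25 → 70 °C
Reagents that add atoms: none
Why: Sonogashira coupling of the aryl iodide with the terminal enyne is followed in the same pot by 5-endo-dig cycloisomerisation of the hydroxyl ortho to the alkyne (Sonogashira coupling/heteroannulation), which leaves the alkene geometry of 11 and the hydrogen-bonded 2-hydroxyl untouched.

Step 5
Reactants: 13 1-[6-hydroxy-2-[(2E)-4-hydroxybut-2-en-2-yl]-1-benzofuran-5-yl]ethan-1-one
Product: 14 (2E)-3-(5-acetyl-6-hydroxy-1-benzofuran-2-yl)but-2-enal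
Conditions: activated MnO2 (excess), CH2Cl2, rt
Reagents that add atoms: none
Why: Activated MnO2 oxidises the allylic alcohol selectively to the conjugated enal and should leave the hydrogen-bonded phenol and the ketone alone (allylic oxidation).

Step 6
Reactants: 14 (2E)-3-(5-acetyl-6-hydroxy-1-benzofuran-2-yl)but-2-enal
Product: 15 1-[6-hydroxy-2-[(2E)-penta-2,4-dien-2-yl]-1-benzofuran-5-yl]ethan-1-one
Conditions: Ph3PCH3Br (2.5 equiv), KOtBu (2.4 equiv), THF, 0 °C; then 14, −78 → 0 °C; aq. NH4Cl
Reagents that add atoms: methyltriphenylphosphonium bromide, C[P+](c1ccccc1)(c1ccccc1)c1ccccc1.[Br-]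
Why: Wittig methylenation converts the aldehyde into the terminal diene, while one extra equivalent of ylide deprotonates the phenol, whose phenoxide shields the ortho-acetyl group from the ylide; the trisubstituted (E)-alkene is not involved.

Step 7
Reactants: 15 1-[6-hydroxy-2-[(2E)-penta-2,4-dien-2-yl]-1-benzofuran-5-yl]ethan-1-one; 8 (7-methoxy-2,2-dimethyl-2H-chromen-6-yl)boronic acid
Product: 16 1-[6-hydroxy-2-[(2E,4S)-4-(7-methoxy-2,2-dimethyl-2H-chromen-6-yl)pent-2-en-2-yl]-1-benzofuran-5-yl]ethan-1-one
Conditions: Ni(cod)2 (10 mol %), chiral spirobiindane aminophosphine ligand (12 mol %, antipode giving (S)), 8 (2 equiv), MeOH/THF, 40 °C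
Reagents that add atoms: none
Why: In this nickel-catalysed enantioselective 1,2-Markovnikov hydroarylation of a 1-aryl-1,3-diene with an arylboronic acid, methanol protonates the zerovalent nickel–diene complex at the terminal CH2 to give a π-allyl nickel species, transmetalation and reductive elimination place the aryl group on the methyl-bearing allyl terminus so that conjugation with the benzofuran and the (E)-geometry are kept, and the chiral ligand sets the (S)-configuration of the new benzylic stereocentre.

Compound list
1 | 5-bromo-2-hydroxy-4-methoxybenzaldehyde | COc1cc(O)c(C=O)cc1Br | starting material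
2 | (2-methylprop-1-en-1-yl)boronic acid | CC(C)=CB(O)O | starting material
3 | 4-bromo-2-[1-(dibenzylamino)-3-methylbut-2-en-1-yl]-5-methoxyphenol (racemic allylic aminophenol) | COc1cc(O)c(C(C=C(C)C)N(Cc2ccccc2)Cc2ccccc2)cc1Br | intermediate
4 | 4-bromo-3-methoxy-6-(3-methylbut-2-en-1-ylidene)cyclohexa-2,4-dien-1-one (ortho-quinone methide) | COC1=CC(=O)C(=CC=C(C)C)C=C1Br | intermediate
5 | 6-bromo-7-methoxy-2,2-dimethyl-2H-chromene | COc1cc2OC(C)(C)C=Cc2cc1Br | intermediate
6 | (7-methoxy-2,2-dimethyl-2H-chromen-6-yl)lithium | COc1cc2OC(C)(C)C=Cc2cc1[Li] | intermediate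
7 | lithium (7-methoxy-2,2-dimethyl-2H-chromen-6-yl)tri(propan-2-yloxy)borate | COc1cc2OC(C)(C)C=Cc2cc1[B-](OC(C)C)(OC(C)C)OC(C)C.[Li+] | intermediate
8 | (7-methoxy-2,2-dimethyl-2H-chromen-6-yl)boronic acid | COc1cc2OC(C)(C)C=Cc2cc1B(O)O | intermediate
9 | 1-(2,4-dihydroxyphenyl)ethan-1-one | CC(=O)c1ccc(O)cc1O | starting material
10 | 1-(2,4-dihydroxy-5-iodophenyl)ethan-1-one | CC(=O)c1cc(I)c(O)cc1O | intermediate
11 | (2E)-3-methylpent-2-en-4-yn-1-ol | C#C/C(C)=C/CO | starting material
12 | 1-[2,4-dihydroxy-5-[(3E)-5-hydroxy-3-methylpent-3-en-1-yn-1-yl]phenyl]ethan-1-one | CC(=O)c1cc(C#C/C(C)=C/CO)c(O)cc1O | intermediate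
13 | 1-[6-hydroxy-2-[(2E)-4-hydroxybut-2-en-2-yl]-1-benzofuran-5-yl]ethan-1-one | CC(=O)c1cc2cc(/C(C)=C/CO)oc2cc1O | intermediate
14 | (2E)-3-(5-acetyl-6-hydroxy-1-benzofuran-2-yl)but-2-enal | CC(=O)c1cc2cc(/C(C)=C/C=O)oc2cc1O | intermediate
15 | 1-[6-hydroxy-2-[(2E)-penta-2,4-dien-2-yl]-1-benzofuran-5-yl]ethan-1-one | CC(=O)c1cc2cc(/C(C)=C/C=C)oc2cc1O | intermediate
16 | 1-[6-hydroxy-2-[(2E,4S)-4-(7-methoxy-2,2-dimethyl-2H-chromen-6-yl)pent-2-en-2-yl]-1-benzofuran-5-yl]ethan-1-one | COc1cc2c(cc1[C@@H](C)/C=C(\C)c1cc3cc(C(C)=O)c(O)cc3o1)C=CC(C)(C)O2 | target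

Total step count: 7
Longest linear sequence: 5 steps (steps 3, 4, 5, 6, 7); the other branch is steps 1 and 2, joined in step 7.

Steps most likely to fail

Step 7. The free ortho-acylphenol of 15 may chelate divalent nickel intermediates and stall turnover, and the ortho-methoxy arylboronic acid may protodeboronate faster than it transmetalates, both of which would erode conversion and enantioselectivity. The fallback sets out from 15: the phenol is acetylated (Ac2O, pyridine, cat. DMAP, CH2Cl2, 0 °C) to 5-acetyl-2-[(2E)-penta-2,4-dien-2-yl]-1-benzofuran-6-yl acetate F1. The nickel-catalysed hydroarylation with 8 is then run on this non-chelating substrate to give 5-acetyl-2-[(2E,4S)-4-(7-methoxy-2,2-dimethyl-2H-chromen-6-yl)pent-2-en-2-yl]-1-benzofuran-6-yl acetate F2. Mild methanolysis (K2CO3, MeOH, 0 °C), which does not touch the benzylic stereocentre, comes back to the route at 16.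

Step 1. Alkenyl transfer to the iminium, which the para-methoxy group deactivates, may be outrun by protodeboronation of the alkenylboronic acid, or the aminophenol may fail to expel the amine. The fallback sets out from 1: 2-methylprop-1-enylmagnesium bromide (2.2 equiv, THF, 0 °C) adds to the aldehyde to give 4-bromo-2-(1-hydroxy-3-methylbut-2-en-1-yl)-5-methoxyphenol F3. Warming F3 in toluene with a trace of pyridinium p-toluenesulfonate dehydrates it to the same ortho-quinone methide 4, which electrocyclises and comes back to the route at 5.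

Step 6. The basic ylide may enolise the enal through its γ-methyl group (geometry scrambling, aldol oligomerisation), and addition to the phenoxide-deactivated push–pull aldehyde may be slow. The fallback sets out from 11 and builds the diene before the benzofuran: MnO2 oxidation gives (2E)-3-methylpent-2-en-4-ynal F4, and Wittig methylenation gives (3E)-3-methylhexa-3,5-dien-1-yne F5, kept in solution because it is volatile. Sonogashira coupling/cycloisomerisation of F5 with 10 under the conditions of step 4 comes back to the route at 15.

Further compounds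
F1 | step 7 | 5-acetyl-2-[(2E)-penta-2,4-dien-2-yl]-1-benzofuran-6-yl acetate | CC(=O)Oc1cc2oc(/C(C)=C/C=C)cc2cc1C(C)=O
F2 | step 7 | 5-acetyl-2-[(2E,4S)-4-(7-methoxy-2,2-dimethyl-2H-chromen-6-yl)pent-2-en-2-yl]-1-benzofuran-6-yl acetate | COc1cc2c(cc1[C@@H](C)/C=C(\C)c1cc3cc(C(C)=O)c(OC(C)=O)cc3o1)C=CC(C)(C)O2
F3 | step 1 | 4-bromo-2-(1-hydroxy-3-methylbut-2-en-1-yl)-5-methoxyphenol | COc1cc(O)c(C(O)C=C(C)C)cc1Br
F4 | step 6 | (2E)-3-methylpent-2-en-4-ynal | C#C/C(C)=C/C=O
F5 | step 6 | (3E)-3-methylhexa-3,5-dien-1-yne | C#C/C(C)=C/C=C
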